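**Retrosynthetic overview**

1. Numbering: ring carbons C1–C14; lactone C2–O–C16(=O)–C15–C1; exocyclic methylene C17. The strategy rests on C9, an acetoxy-bearing sp3 carbon of the 14-membered carbocycle that is bonded directly to sp2 C8 of the C7=C8 alkene and lies far from the lactone stereocentres C1 and C2.
2. Key disconnection C8–C9: an (E)-C8 alkenyl iodide and a racemic C9 alpha-chloro acetate in one chain, joined by an enantioconvergent nickel-catalysed reductive coupling that closes the carbocycle and sets C9.
3. Precursor 31 comes from butenolide 14 (C2–C8 arm, from geranyl acetate and ethyl propiolate) and iodide 22 (C9–C14 chain, from but-3-yn-1-ol) by trans-selective cuprate addition; then C15 phosphonate, C9 aldehyde and acetyl chloride.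
4. Ring order: five-membered lactone (step 8), then the 14-membered carbocycle (step 19); the C15=C17 methylene is made last from the phosphonate (step 20).

Key step: step 19

Remark: the sense of induction of (R,R)-ProPhenol in step 7 and of the bis(oxazoline) ligand in step 19 is taken as written; if Mosher analysis or correlation shows the opposite sense, the antipodal ligand is used with nothing else changed.

**Route**

Step 1
Reactants: 1 geranyl acetate
Product: 2 (2E)-5-(3,3-dimethyloxiran-2-yl)-3-methylpent-2-en-1-yl acetate (racemic)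
Conditions: mCPBA (1.05 equiv), NaHCO3, CH2Cl2, 0 °C
Reagents that add atoms: 3-chloroperbenzoic acid, O=C(OO)c1cccc(Cl)c1
Why: Prilezhaev epoxidation should take the 6,7-alkene selectively because the 2,3-alkene is deactivated by the allylic acetate; the epoxide stereocentre is lost in step 2.

Step 2
Reactants: 2 epoxygeranyl acetate
Product: 3 (2E)-3-methyl-6-oxohex-2-en-1-yl acetate
Conditions: HIO4·2H2O, THF/Et2O, 0 °C
Reagents that add atoms: none
Why: Periodic acid opens the trisubstituted epoxide to the diol and cleaves it in the same flask (Malaprade-type glycol cleavage), which should give the aldehyde and acetone without touching the allylic acetate.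

Step 3
Reactants: 3 acetoxy aldehyde
Product: 4 (2E)-3-methylhept-2-en-6-yn-1-ol
Conditions: dimethyl (1-diazo-2-oxopropyl)phosphonate, K2CO3, MeOH, 0 °C to rt
Reagents that add atoms: dimethyl (1-diazo-2-oxopropyl)phosphonate, CC(=O)C(=[N+]=[N-])P(=O)(OC)OC
Why: Seyferth–Gilbert homologation with the Ohira–Bestmann reagent should convert the aldehyde into the terminal alkyne, and the K2CO3/MeOH medium methanolyses the acetate in the same operation.

Step 4
Reactants: 4 enynol
Product: 6 (2E)-3-methyloct-2-en-6-yn-1-ol, via dilithio derivative 5 (not isolated)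
Conditions: n-BuLi (2.1 equiv), THF, −78 to −20 °C; MeI (1.05 equiv), −78 °C to rt; H2O
Reagents that add atoms: iodomethane, CI
Why: Acetylide alkylation: in THF without polar additive the carbon end of the alkoxide–acetylide is by far the better nucleophile towards one equivalent of MeI.

Step 5
Reactants: 6 methyl enynol
Product: 8 (2E,6E)-7-iodo-3-methylocta-2,6-dien-1-ol, via alkenylzirconocene 7 (not isolated)
Conditions: Cp2Zr(H)Cl (3 equiv), THF, 50 °C; I2, 0 °C; H2O
Reagents that add atoms: iodine, II
Why: Hydrozirconation–iodination: syn addition of Zr–H, equilibrated by excess reagent at 50 °C to place zirconium on the less hindered methyl-bearing carbon, then iodinolysis with retention should give the (E)-2-iodo-2-alkene (one equivalent of reagent is consumed by the hydroxyl group).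

Step 6
Reactants: 8 iodo dienol
Product: 9 (2E,6E)-7-iodo-3-methylocta-2,6-dienal
Conditions: activated MnO2 (excess), CH2Cl2, rt
Reagents that add atoms: none
Why: Allylic alcohol oxidation with MnO2 is chemoselective and should not isomerise the trisubstituted alkenes or touch the alkenyl iodide.

Step 7
Reactants: 9 iodo dienal; 10 ethyl propiolate
Product: 12 ethyl (4S,5E,9E)-4-hydroxy-10-iodo-6-methylundeca-5,9-dien-2-ynoate, via alkynylzinc 11 (not isolated)
Conditions: (R,R)-ProPhenol (20 mol%), Ph3P=O (40 mol%), Me2Zn (3 equiv), toluene, 4 °C; aq NH4Cl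
Reagents that add atoms: none
Why: Zinc–ProPhenol catalysed asymmetric alkynylation of an enal: the dinuclear zinc catalyst binds the aldehyde and 11 and delivers the alkynyl group to one face, so the carbinol stereocentre (the future C2) is set by catalyst control.

Step 8
Reactants: 12 hydroxy ynoate
Product: 14 (5R)-5-[(1E,5E)-6-iodo-2-methylhepta-1,5-dien-1-yl]furan-2(5H)-one, via Z-hydroxy enoate 13 (not isolated)
Conditions: H2 (1 atm), Pd/CaCO3 poisoned with Pb(OAc)2 (Lindlar catalyst), quinoline, EtOAc, rt; then PPTS (cat.), CH2Cl2, rt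
Reagents that add atoms: none
Why: Lindlar semihydrogenation of the electron-poor alkyne gives the Z-enoate, which lactonises with loss of ethanol; the activated ynoate should be reduced much faster than the hindered alkenyl iodide is hydrogenolysed.

Step 9
Reactants: 15 but-3-yn-1-ol
Product: 16 (but-3-yn-1-yloxy)(tert-butyl)dimethylsilane
Conditions: TBSCl, imidazole, CH2Cl2, 0 °C to rt
Reagents that add atoms: tert-butyldimethylsilyl chloride, CC(C)(C)[Si](C)(C)Cl
Why: Standard silylation of a primary alcohol.

Step 10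
Reactants: 16 silyl butynyl ether
Product: 19 (3E)-6-[(tert-butyldimethylsilyl)oxy]-4-methylhex-3-en-1-ol, via alkenylalane 17 (not isolated), via lithium alanate 18 (not isolated)
Conditions: Me3Al (2.5 equiv), Cp2ZrCl2 (20 mol%), CH2Cl2, 0 °C to rt; excess Me3Al evaporated; n-BuLi, THF, −78 °C; ethylene oxide, −78 to 0 °C; aq Rochelle salt
Reagents that add atoms: trimethylaluminium, C[Al](C)C; ethylene oxide, C1CO1
Why: Negishi zirconium-catalysed carboalumination adds Me–Al syn across the terminal alkyne with methyl on the internal carbon, and the derived alanate opens ethylene oxide with retention, which fixes the E trisubstituted C11=C12 alkene.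

Step 11
Reactants: 19 mono-silyl diol
Product: 20 tert-butyl({(3E)-6-[(4-methoxybenzyl)oxy]-3-methylhex-3-en-1-yl}oxy)dimethylsilane
Conditions: NaH, PMBCl, TBAI (cat.), THF/DMF, 0 °C to rt
Reagents that add atoms: 4-methoxybenzyl chloride, COc1ccc(CCl)cc1
Why: Williamson etherification of the free primary alcohol; the TBS ether is stable to NaH.

Step 12
Reactants: 20 PMB silyl diether
Product: 21 (3E)-6-[(4-methoxybenzyl)oxy]-3-methylhex-3-en-1-ol
Conditions: TBAF, THF, rt
Reagents that add atoms: none
Why: Fluoride-mediated desilylation leaves the PMB ether and the alkene untouched.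

Step 13
Reactants: 21 PMB alcohol
Product: 22 1-({[(3E)-6-iodo-4-methylhex-3-en-1-yl]oxy}methyl)-4-methoxybenzene
Conditions: I2, PPh3, imidazole, CH2Cl2, 0 °C to rt
Reagents that add atoms: iodine, II
Why: Appel-type iodination of a primary alcohol through the alkoxyphosphonium iodide.

Step 14
Reactants: 22 homoallylic iodide (2.4 equiv); 14 butenolide
Product: 25 (4R,5R)-5-[(1E,5E)-6-iodo-2-methylhepta-1,5-dien-1-yl]-4-{(3E)-6-[(4-methoxybenzyl)oxy]-3-methylhex-3-en-1-yl}dihydrofuran-2(3H)-one, via alkyllithium 23 (not isolated), via lithium dialkylcuprate 24 (not isolated)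
Conditions: t-BuLi (2 equiv per iodide), Et2O, −78 °C; CuI (1.25 equiv), −40 °C; 14, −78 to −40 °C; aq NH4Cl
Reagents that add atoms: none
Why: Iodine–lithium exchange and transmetalation give a Gilman cuprate whose 1,4-addition to the butenolide occurs anti to the C2 substituent, which sets C1 trans to C2 by substrate control; at −78 °C conjugate addition should outrun any reaction with the alkenyl iodide.

Step 15
Reactants: 25 trans-lactone
Product: 27 diethyl [(3R,4S,5S)-5-[(1E,5E)-6-iodo-2-methylhepta-1,5-dien-1-yl]-4-{(3E)-6-[(4-methoxybenzyl)oxy]-3-methylhex-3-en-1-yl}-2-oxotetrahydrofuran-3-yl]phosphonate, via enol phosphate 26 (not isolated)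
Conditions: LDA (2.3 equiv), THF, −78 °C; ClP(O)(OEt)2 (1.1 equiv), −78 to 0 °C; AcOH in Et2O
Reagents that add atoms: diethyl chlorophosphate, CCOP(=O)(Cl)OCC
Why: Phosphate–phosphonate rearrangement: deprotonation and O-phosphorylation give 26, and the second equivalent of LDA induces the 1,3-shift of phosphorus from oxygen to carbon; protonation should place phosphorus trans to the C1 chain, and C15 is in any case destroyed in step 20.

Step 16
Reactants: 27 PMB phosphono lactone
Product: 28 diethyl [(3R,4S,5S)-4-[(3E)-6-hydroxy-3-methylhex-3-en-1-yl]-5-[(1E,5E)-6-iodo-2-methylhepta-1,5-dien-1-yl]-2-oxotetrahydrofuran-3-yl]phosphonate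
Conditions: DDQ, CH2Cl2/pH 7 buffer (10:1), 0 °C
Reagents that add atoms: none
Why: Oxidative PMB ether cleavage by DDQ under buffered conditions should leave the alkenes, the alkenyl iodide, the lactone and the phosphonate untouched.

Step 17
Reactants: 28 hydroxy phosphono lactone
Product: 29 diethyl [(3R,4S,5S)-5-[(1E,5E)-6-iodo-2-methylhepta-1,5-dien-1-yl]-4-[(3E)-3-methyl-6-oxohex-3-en-1-yl]-2-oxotetrahydrofuran-3-yl]phosphonate
Conditions: Dess–Martin periodinane, NaHCO3, CH2Cl2, 0 °C to rt; used crude
Reagents that add atoms: none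
Why: Dess–Martin oxidation under bicarbonate buffer should give the beta,gamma-unsaturated C9 aldehyde without migration of the C11=C12 alkene, provided it is used at once.

Step 18
Reactants: 29 C9 aldehyde; 30 acetyl chloride
Product: 31 diethyl [(3R,4S,5S)-4-[(3E)-6-acetoxy-6-chloro-3-methylhex-3-en-1-yl]-5-[(1E,5E)-6-iodo-2-methylhepta-1,5-dien-1-yl]-2-oxotetrahydrofuran-3-yl]phosphonate (both C9 epimers)
Conditions: AcCl (1.5 equiv), ZnCl2 (10 mol%), CH2Cl2, −20 to 0 °C; used crude
Reagents that add atoms: none
Why: Lewis acid catalysed addition of an acyl chloride across the aldehyde C=O gives the alpha-chloroalkyl ester as both C9 epimers, which is all the stereoconvergent step requires, and no base is present to touch the phosphonate methine.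

Step 19
Reactants: 31 iodo chloro acetate
Product: 32 (1S,2S,9R,15R,3E,7E,11E)-9-acetoxy-15-(diethoxyphosphoryl)cembra-3,7,11-trien-16,2-olide
Conditions: NiBr2·glyme (20 mol%), cyclopropane-1,1-diyl-bridged indanyl bis(oxazoline) L* (24 mol%, antipode giving 9R), Mn powder (3 equiv), NaI (0.5 equiv), DMA, 0 °C; 31 added by syringe pump over 12 h (2 mM final)
Reagents that add atoms: none
Why: Proposed new method: zerovalent nickel should insert into the C8–I bond with retention of the E geometry, while monovalent nickel formed on reduction by manganese abstracts chlorine from either C9 epimer to give one planar alpha-acetoxy radical, which is captured by the chiral alkenylnickel so that reductive elimination from trivalent nickel forms C8–C9. The closest known reaction types are nickel-catalysed enantioconvergent couplings of racemic alpha-haloalkyl esters and asymmetric reductive cross-electrophile couplings of alkenyl halides with secondary alkyl chlorides, neither of which has been used to close a macrocycle. The 14-membered carbocycle closes in the bond-forming event itself: intramolecular radical capture gives a 15-membered nickelacycle that contracts by reductive elimination. The new C9 stereocentre is set by the bis(oxazoline)-bound nickel alone, because both epimers of 31 pass through the same radical and C1 and C2 are too remote to bias its faces. The step needs ring closure to outrun dimerisation and hydrodehalogenation; slow addition of 31 to the catalyst solution, and oxidative addition of the alkenyl iodide being faster than chlorine abstraction, should secure this. The conditions contain no base, so the allylic C2–O lactone bond, the phosphonate methine and the acetate are expected to survive.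

Step 20
Reactants: 32 macrocyclic phosphono lactone
Product: 33 (1R,2S,9R,3E,7E,11E)-9-acetoxycembra-3,7,11,15(17)-tetraen-16,2-olide (CNP0129197.1)
Conditions: K2CO3, 37% aq HCHO, THF, 0 °C to rt
Reagents that add atoms: formaldehyde, C=O
Why: Horner–Wadsworth–Emmons methylenation of the alpha-phosphono lactone is mild enough to leave the secondary acetate and C1, C2 and C9 untouched, and it removes the epimerisable C15 centre.

**Compound list**

1 | geranyl acetate | CC(C)=CCC/C(C)=C/COC(C)=O | starting material
2 | (2E)-5-(3,3-dimethyloxiran-2-yl)-3-methylpent-2-en-1-yl acetate (racemic) | CC1(C)OC1CC/C(C)=C/COC(C)=O | intermediate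
3 | (2E)-3-methyl-6-oxohex-2-en-1-yl acetate | O=CCC/C(C)=C/COC(C)=O | intermediate
4 | (2E)-3-methylhept-2-en-6-yn-1-ol | C#CCC/C(C)=C/CO | intermediate
5 | dilithio derivative of 4 (lithium alkoxide, lithium acetylide) | [Li]C#CCC/C(C)=C/CO[Li] | intermediate (not isolated)
6 | (2E)-3-methyloct-2-en-6-yn-1-ol | CC#CCC/C(C)=C/CO | intermediate
7 | C8 alkenylzirconocene chloride of 6, oxygen bound to a second zirconocene chloride | C/C(=C\CC/C(C)=C/CO[Zr](Cl)(C1C=CC=C1)C1C=CC=C1)[Zr](Cl)(C1C=CC=C1)C1C=CC=C1 | intermediate (not isolated)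
8 | (2E,6E)-7-iodo-3-methylocta-2,6-dien-1-ol | OC/C=C(\C)CC/C=C(\C)I | intermediate
9 | (2E,6E)-7-iodo-3-methylocta-2,6-dienal | O=C/C=C(\C)CC/C=C(\C)I | intermediate
10 | ethyl propiolate | C#CC(=O)OCC | starting material
11 | ethyl 3-(methylzincio)prop-2-ynoate | C[Zn]C#CC(=O)OCC | intermediate (not isolated)
12 | ethyl (4S,5E,9E)-4-hydroxy-10-iodo-6-methylundeca-5,9-dien-2-ynoate | CCOC(=O)C#C[C@@H](O)/C=C(\C)CC/C=C(\C)I | intermediate
13 | ethyl (2Z,4R,5E,9E)-4-hydroxy-10-iodo-6-methylundeca-2,5,9-trienoate | CCOC(=O)/C=C\[C@@H](O)/C=C(\C)CC/C=C(\C)I | intermediate (not isolated)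
14 | (5R)-5-[(1E,5E)-6-iodo-2-methylhepta-1,5-dien-1-yl]furan-2(5H)-one | O=C1O[C@@H](/C=C(\C)CC/C=C(\C)I)C=C1 | intermediate
15 | but-3-yn-1-ol | C#CCCO | starting material
16 | (but-3-yn-1-yloxy)(tert-butyl)dimethylsilane | C#CCCO[Si](C)(C)C(C)(C)C | intermediate
17 | {(1E)-4-[(tert-butyldimethylsilyl)oxy]-2-methylbut-1-en-1-yl}dimethylaluminium | C[Al](C)/C=C(\C)CCO[Si](C)(C)C(C)(C)C | intermediate (not isolated)
18 | lithium butyl{(1E)-4-[(tert-butyldimethylsilyl)oxy]-2-methylbut-1-en-1-yl}dimethylaluminate | [Li+].CCCC[Al-](C)(C)/C=C(\C)CCO[Si](C)(C)C(C)(C)C | intermediate (not isolated)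
19 | (3E)-6-[(tert-butyldimethylsilyl)oxy]-4-methylhex-3-en-1-ol | OCC/C=C(\C)CCO[Si](C)(C)C(C)(C)C | intermediate
20 | tert-butyl({(3E)-6-[(4-methoxybenzyl)oxy]-3-methylhex-3-en-1-yl}oxy)dimethylsilane | COc1ccc(COCC/C=C(\C)CCO[Si](C)(C)C(C)(C)C)cc1 | intermediate
21 | (3E)-6-[(4-methoxybenzyl)oxy]-3-methylhex-3-en-1-ol | COc1ccc(COCC/C=C(\C)CCO)cc1 | intermediate
22 | 1-({[(3E)-6-iodo-4-methylhex-3-en-1-yl]oxy}methyl)-4-methoxybenzene | COc1ccc(COCC/C=C(\C)CCI)cc1 | intermediate
23 | {(3E)-6-[(4-methoxybenzyl)oxy]-3-methylhex-3-en-1-yl}lithium | [Li]CC/C(C)=C/CCOCc1ccc(OC)cc1 | intermediate (not isolated)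
24 | lithium bis{(3E)-6-[(4-methoxybenzyl)oxy]-3-methylhex-3-en-1-yl}cuprate | [Li+].COc1ccc(COCC/C=C(\C)CC[Cu-]CC/C(C)=C/CCOCc2ccc(OC)cc2)cc1 | intermediate (not isolated)
25 | (4R,5R)-5-[(1E,5E)-6-iodo-2-methylhepta-1,5-dien-1-yl]-4-{(3E)-6-[(4-methoxybenzyl)oxy]-3-methylhex-3-en-1-yl}dihydrofuran-2(3H)-one | COc1ccc(COCC/C=C(\C)CC[C@@H]2CC(=O)O[C@H]2/C=C(\C)CC/C=C(\C)I)cc1 | intermediate
26 | diethyl (4R,5R)-5-[(1E,5E)-6-iodo-2-methylhepta-1,5-dien-1-yl]-4-{(3E)-6-[(4-methoxybenzyl)oxy]-3-methylhex-3-en-1-yl}-4,5-dihydrofuran-2-yl phosphate | COc1ccc(COCC/C=C(\C)CC[C@@H]2C=C(OP(=O)(OCC)OCC)O[C@H]2/C=C(\C)CC/C=C(\C)I)cc1 | intermediate (not isolated)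
27 | diethyl [(3R,4S,5S)-5-[(1E,5E)-6-iodo-2-methylhepta-1,5-dien-1-yl]-4-{(3E)-6-[(4-methoxybenzyl)oxy]-3-methylhex-3-en-1-yl}-2-oxotetrahydrofuran-3-yl]phosphonate | COc1ccc(COCC/C=C(\C)CC[C@@H]2[C@@H](P(=O)(OCC)OCC)C(=O)O[C@H]2/C=C(\C)CC/C=C(\C)I)cc1 | intermediate
28 | diethyl [(3R,4S,5S)-4-[(3E)-6-hydroxy-3-methylhex-3-en-1-yl]-5-[(1E,5E)-6-iodo-2-methylhepta-1,5-dien-1-yl]-2-oxotetrahydrofuran-3-yl]phosphonate | OCC/C=C(\C)CC[C@@H]1[C@@H](P(=O)(OCC)OCC)C(=O)O[C@H]1/C=C(\C)CC/C=C(\C)I | intermediate
29 | diethyl [(3R,4S,5S)-5-[(1E,5E)-6-iodo-2-methylhepta-1,5-dien-1-yl]-4-[(3E)-3-methyl-6-oxohex-3-en-1-yl]-2-oxotetrahydrofuran-3-yl]phosphonate | O=CC/C=C(\C)CC[C@@H]1[C@@H](P(=O)(OCC)OCC)C(=O)O[C@H]1/C=C(\C)CC/C=C(\C)I | intermediate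
30 | acetyl chloride | CC(=O)Cl | starting material
31 | diethyl [(3R,4S,5S)-4-[(3E)-6-acetoxy-6-chloro-3-methylhex-3-en-1-yl]-5-[(1E,5E)-6-iodo-2-methylhepta-1,5-dien-1-yl]-2-oxotetrahydrofuran-3-yl]phosphonate (both C9 epimers) | CC(=O)OC(Cl)C/C=C(\C)CC[C@@H]1[C@@H](P(=O)(OCC)OCC)C(=O)O[C@H]1/C=C(\C)CC/C=C(\C)I | intermediate
32 | (1S,2S,9R,15R,3E,7E,11E)-9-acetoxy-15-(diethoxyphosphoryl)cembra-3,7,11-trien-16,2-olide | CCOP(=O)(OCC)[C@H]1C(=O)O[C@H]2/C=C(\C)CC/C=C(\C)[C@H](OC(C)=O)C/C=C(\C)CC[C@H]12 | intermediate
33 | (1R,2S,9R,3E,7E,11E)-9-acetoxycembra-3,7,11,15(17)-tetraen-16,2-olide (CNP0129197.1) | C=C1C(=O)O[C@H]2/C=C(\C)CC/C=C(\C)[C@H](OC(C)=O)C/C=C(\C)CC[C@H]12 | target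

**Step count**

Total: 20 steps. Longest linear sequence: 15 steps (steps 1–8, then 14–20); the C9–C14 chain takes 5 steps (9–13).

**Steps most likely to fail**

1. Step 19 (ring closure). What may go wrong: intermolecular coupling or hydrodehalogenation outruns capture of the C9 radical by the alkenylnickel of the same molecule, or the catalyst discriminates the two faces of the radical poorly, so that a mixture of C9 epimers results. Fallback by known chemistry, setting out from aldehyde 29: CrCl2 (excess) with catalytic NiCl2 in DMSO/THF at high dilution would close the same C8–C9 bond by an intramolecular Nozaki–Hiyama–Kishi reaction and give the macrocyclic allylic alcohols F1 as a mixture at C9. Dess–Martin periodinane would converge both epimers on the macrocyclic enone F2. Corey–Bakshi–Shibata reduction with (S)-2-methyl-CBS-oxazaborolidine and catecholborane, the alkenyl group acting as the large substituent, should give the (9R)-alcohol F3. Ac2O, DMAP and pyridine then give 32, where the route is rejoined.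

2. Step 18 (chloro acetate formation). What may go wrong: under the Lewis acid the beta,gamma-unsaturated aldehyde isomerises into conjugation, or the chloro acetate loses HCl towards C10. The fallback avoids the free aldehyde and sets out from alcohol 28. PhSSPh and n-Bu3P would give the phenyl sulfide F8. N-Chlorosuccinimide would chlorinate alpha to sulfur to give the alpha-chloro sulfide F9, which CsOAc would convert in the same flask into the alpha-acetoxy sulfide F10. SO2Cl2 at −78 °C with excess 2-methylbut-2-ene as scavenger would then cleave the C–S bond through the chlorosulfonium ion and give 31, where the route is rejoined.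

3. Step 8 (semihydrogenation). What may go wrong: hydrogenolysis of the C8–I bond or over-reduction competes with the alkyne reduction. The fallback builds the butenolide by ring-closing metathesis and sets out from enal 9. Vinylmagnesium bromide at −78 °C would give the racemic dienol F4. Immobilised Candida antarctica lipase B with vinyl acetate should acetylate the (R)-enantiomer selectively (vinyl as the medium group) to give the acetate F5. K2CO3/MeOH would free the (R)-dienol F6, and acryloyl chloride/Et3N would give the acrylate F7. The second-generation Grubbs catalyst in CH2Cl2 at 40 °C should then close the five-membered ring on the monosubstituted alkene and give 14, where the route is rejoined.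

**Further compounds**

F1 | step 19 | diethyl phosphonate of the macrocyclic C9 alcohol (9-hydroxy analogue of 32, both C9 epimers) | CCOP(=O)(OCC)[C@H]1C(=O)O[C@H]2/C=C(\C)CC/C=C(\C)C(O)C/C=C(\C)CC[C@H]12
F2 | step 19 | macrocyclic C9 enone (9-oxo analogue of 32) | CCOP(=O)(OCC)[C@H]1C(=O)O[C@H]2/C=C(\C)CC/C=C(\C)C(=O)C/C=C(\C)CC[C@H]12
F3 | step 19 | macrocyclic (9R)-alcohol (deacetyl 32) | CCOP(=O)(OCC)[C@H]1C(=O)O[C@H]2/C=C(\C)CC/C=C(\C)[C@H](O)C/C=C(\C)CC[C@H]12
F4 | step 8 | (4E,8E)-9-iodo-5-methyldeca-1,4,8-trien-3-ol (racemic) | OC(C=C)/C=C(\C)CC/C=C(\C)I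
F5 | step 8 | (3R,4E,8E)-9-iodo-5-methyldeca-1,4,8-trien-3-yl acetate | CC(=O)O[C@@H](/C=C(\C)CC/C=C(\C)I)C=C
F6 | step 8 | (3R,4E,8E)-9-iodo-5-methyldeca-1,4,8-trien-3-ol | O[C@@H](/C=C(\C)CC/C=C(\C)I)C=C
F7 | step 8 | (3R,4E,8E)-9-iodo-5-methyldeca-1,4,8-trien-3-yl prop-2-enoate | C=CC(=O)O[C@@H](/C=C(\C)CC/C=C(\C)I)C=C
F8 | step 18 | C9 phenyl sulfide of 28 (phenylthio in place of hydroxyl) | c1ccccc1SCC/C=C(\C)CC[C@@H]1[C@@H](P(=O)(OCC)OCC)C(=O)O[C@H]1/C=C(\C)CC/C=C(\C)I
F9 | step 18 | C9 alpha-chloro phenyl sulfide (both C9 epimers) | ClC(Sc1ccccc1)C/C=C(\C)CC[C@@H]1[C@@H](P(=O)(OCC)OCC)C(=O)O[C@H]1/C=C(\C)CC/C=C(\C)I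
F10 | step 18 | C9 alpha-acetoxy phenyl sulfide (both C9 epimers) | CC(=O)OC(Sc1ccccc1)C/C=C(\C)CC[C@@H]1[C@@H](P(=O)(OCC)OCC)C(=O)O[C@H]1/C=C(\C)CC/C=C(\C)I
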